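The runs come from a simulation from invented constants.

At the last two readings of the theta run, 30.0 h and 50.0 h, you see the target climbing at a late slope of 0.00285 h⁻¹ (fraction of the charge per hour, from readings with a scatter of 0.5 percentage points), and this slope, run back to zero, leaves a lag L of 19.1 h.

- theta: solid substrate 0.050 M; capture agent 1.2 mM; gas 22 mM (held); run made earlier
- flask: solid substrate 0.050 M; capture agent 2.50 mM; gas 22 mM (held); time 10 d

- theta (time / h: target / %): 4.00: 0; 6.00: 0.2; 10.0: 0; 20.0: 2.2; 30.0: 3.1; 50.0: 8.8

(standard deviation of a reading: 0.5 percentage points)

- solid substrate is a solid; its amount is given per volume of the solution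
- at the start none of the gas is in solution
- at the start none of the solid substrate is in solution
- no earlier run changes the charge of capture agent; that part of a forecast is a guess

* amount of target in percent of the solid substrate charged, at 25 h, 3.0 d, 6.0 d and 10 d

My guess for the new flask is that each capture agent withholds one solid substrate, which puts the end state at a ceiling C, one minus the ratio of the two charges, of 95.0%. I also guess that the late slope carries over unchanged, since no earlier run varies the agent. C divided by the slope is the filling time τ, the time needed to reach C at the late slope, and it comes to 13.9 d.

Two extremes follow. If the slope holds, a straight line from L gives 35.6% at 6.0 d and 63.0% at 10 d. If the slope shrinks with whatever is still missing from C, an exponential with time constant τ gives 29.7% and 46.0%. The line stays below C at 10 d because the span after L is shorter than τ, so neither extreme is excluded, and for 10 d I commit to the middle, 54.5%. Watch the stretch after 6.0 d, where the gap between the two grows from 5.9 points to 17 points.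

The forecast differs: it reads a square law and reasons, “The agent must therefore turn over, acting like a catalyst”, giving 4.5%, 33%, 78% and 93%.

The flask gives 2.22%, 14.8%, 35.7% and 55.7%.

    capture agent + adduct → trapped intermediate (k = 1.50 L mol⁻¹ h⁻¹)
    gas ⇌ reagent, rate k2*(csat - [reagent]) (kL = 0.0690 h⁻¹)
    adduct → target (k = 0.00760 h⁻¹)
    solid substrate ⇌ starting material, rate k4*(cs4 - [starting material]) while solid is left; crystals form when [starting material] > cs4 (solubility = 24.0 mM, k = 0.110 h⁻¹)
    starting material + reagent ⇌ adduct (K = 61.0 L mol⁻¹, k = 42.0 L mol⁻¹ h⁻¹)

At 6.0 d the flask sits on the line, and at 10 d it lies below the line and above the curve; over those last days τ, reckoned anew, has grown to 19.0 d. By that step alone adduct has a half-life of 3.80 d on its way to target, much longer than the 0.77 h that starting material has at 10.0 d by the forward rate alone of its path into adduct, a path whose backward turnover is 98% of the forward one. The rate constant of adduct going to target, multiplied by the adduct, gives a fraction of the charge per hour of 0.00279 h⁻¹ at 5.00 d, against 0.00169 h⁻¹ at 10.0 d.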